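**Strategy.** The route rests on cutting both C–CH3 bonds at cyclobutane C1 and C2. In the target these methyls are cis to each other and to the C3/C4 carboxyls, which is where the ring-fusion hydrogens of a cis-fused five-membered imide on the maleic anhydride photodimer sit. The precursor is therefore the meso mono-N-phenylimide of cis,trans,cis-cyclobutanetetracarboxylic acid with free C3/C4 acids. As its dilithium dicarboxylate it is enolised and methylated twice at the imide α-carbons, which sets both quaternary centres with retention in one operation. The imide carbonyls are later reduced to a dialdehyde from which both 4-methoxy-3-methyl-2-pyrone rings are grown.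

Key step: step 2

Remark on the chemistry (assumption): the target is meso (methyls and C3/C4 carboxyls on one face, both pyrone rings on the other), so only relative stereocontrol is needed; C1/C2 denote the methyl-bearing ring carbons and C3/C4 the carboxyl-bearing ones throughout, and unsymmetrical intermediates (3, 6, 9, 11, 12, 17, 18, F3, F6) are racemic or diastereomeric mixtures whose SMILES show one enantiomer.

**Route**

Step 1
Reactants: 1 cis,trans,cis-cyclobutane-1,2,3,4-tetracarboxylic dianhydride; 2 aniline
Product: 5 imide diacid (N-phenylimide across C1/C2; free cis CO2H groups on C3/C4 on the face opposite to the imide ring), via amic acid anhydride 3 (not isolated), via imide anhydride 4 (not isolated)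
Conditions: 1 (2 equiv), PhNH2 (1 equiv, slow addition), AcOH, 25 °C then reflux; then H2O, 80 °C
Reagents that add atoms: water, O
Why: Anhydride aminolysis followed by thermal dehydrative imidisation in acetic acid is the standard N-aryl imide synthesis, an excess of 1 keeping the second anhydride largely intact until water hydrolyses it, and the neutral bis-imide and the water-soluble tetra-acid are removed by acid–base extraction; all four stereocentres are carried over from 1, the five-membered imide being possible only cis-fused.

Step 2
Reactants: 5 imide diacid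
Product: 7 dimethyl imide diacid (CH3 on both ring-fusion carbons C1/C2; both CH3 cis to the C3/C4 CO2H groups), via monomethyl imide dicarboxylate 6 (not isolated)
Conditions: LiN(iPr)2 (3.2 equiv), THF–DMPU, −78 → −40 °C; MeI (1.1 equiv), −78 °C; LiN(iPr)2 (1.5 equiv), −78 → −40 °C; MeI (3 equiv), −78 → −20 °C; 1 M HCl
Reagents that add atoms: iodomethane, CI
Why: Two equivalents of LiN(iPr)2 turn the C3/C4 acids into lithium carboxylates, a third removes a ring-fusion proton α to an imide carbonyl, and the lithium enolate attacks iodomethane in an SN2 step; after this first C–CH3 bond has formed (6), the same sequence is run at the neighbouring ring-fusion carbon. The closest known reaction type is the α-alkylation of cis-fused bicyclic succinimide enolates at the ring-fusion carbon. No ring is closed. Each new quaternary centre (C1 and C2) is controlled by the cis-fused five-membered imide ring: a trans-fused 3-azabicyclo[3.2.0]heptane is too strained to form, so the methyl can only enter on the exo face where the hydrogen stood, which places both methyls cis to each other and to the C3/C4 carboxylates. The step needs site selectivity for C1/C2 over C3/C4 and an intact cyclobutane; both follow from the carboxylates, whose α-protons are far less acidic than the imide α-protons (no epimerisation or methylation at C3/C4) and which cannot stabilise the carbanion that a β-cleavage of the ring from the enolate would leave, while O-methylation of lithium carboxylates is slow at these temperatures.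

Step 3
Reactants: 7 dimethyl imide diacid
Product: 8 di-tert-butyl ester of 7 (CO2tBu on C3/C4; imide unchanged)
Conditions: Cl3CC(=NH)OtBu (4 equiv), BF3·OEt2 (cat.), CH2Cl2–cyclohexane, 25 °C
Reagents that add atoms: tert-butyl 2,2,2-trichloroacetimidate, CC(C)(C)OC(=N)C(Cl)(Cl)Cl
Why: Acid-catalysed tert-butyl transfer from the trichloroacetimidate alkylates the carboxyl oxygen (imidate esterification), so the carboxyl carbon is never activated and the cis-diacid cannot close to an anhydride or epimerise.

Step 4
Reactants: 8 di-tert-butyl ester imide
Product: 10 cyclic anhydride across C1/C2 (CO2tBu on C3/C4 and both CH3 on the opposite face), via amic acid 9 (not isolated)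
Conditions: LiOH (3 equiv), THF–H2O, 25–40 °C; then 1 M HCl/EtOAc (two phases), 25–40 °C
Reagents that add atoms: lithium hydroxide, [Li+].[OH-]
Why: Hydroxide opens the N-aryl imide while tert-butyl esters resist saponification, and in dilute acid the carboxyl group of the tetrasubstituted cis-succinanilic acid attacks the neighbouring anilide and expels aniline (intramolecular carboxyl-assisted amide cleavage, accelerated by the two quaternary carbons), the anhydride being drawn into the organic layer and anilinium chloride into water; no stereocentre is involved.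

Step 5
Reactants: 10 anhydride
Product: 12 cis-fused γ-lactone (C1 CH2–O; C2 C=O; CO2tBu on C3/C4), via hydroxy acid 11 (not isolated)
Conditions: NaBH4 (2 equiv), THF, 0 → 25 °C; then 1 M HCl, 0 → 25 °C
Reagents that add atoms: none
Why: Borohydride reduction of a cyclic anhydride to the lactone: hydride attack gives the hydroxy carboxylate, which NaBH4 cannot reduce further and which lactonises on acidification, the tert-butyl esters being inert and the symmetric anhydride giving a single racemic lactone.

Step 6
Reactants: 12 lactone
Product: 13 meso diol (CH2OH and CH3 on each of C1/C2; CO2tBu on C3/C4)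
Conditions: LiBH4 (2 equiv), THF, 0 → 25 °C; cold dilute HCl work-up
Reagents that add atoms: none
Why: LiBH4 reduces the s-cis lactone carbonyl to the 1,4-diol (chemoselective borohydride ester reduction) far faster than it attacks the two hindered tert-butyl esters, and the meso diol is formed without change at any stereocentre.

Step 7
Reactants: 13 diol
Product: 14 meso cis-dialdehyde (CHO and CH3 on each of C1/C2)
Conditions: (COCl)2, DMSO, CH2Cl2, −78 °C; Et3N, −78 → 0 °C
Reagents that add atoms: none
Why: In the Swern oxidation both primary alcohols are converted into alkoxysulfonium salts before Et3N is added, so the 1,4-diol gives the dialdehyde without a lactol that could be oxidised to the lactone, and the formyl groups sit on quaternary carbons and cannot epimerise.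

Step 8
Reactants: 14 dialdehyde; 15 ethyl 2-methyl-3-oxobutanoate
Product: 17 bis-aldol (each of C1/C2 carries CH(OH)CH2C(=O)CH(CH3)CO2Et), via dilithium dienolate 16 (not isolated)
Conditions: 15 (5 equiv), LiN(iPr)2 (10 equiv), THF, −78 → 0 °C; then 14, −78 → −20 °C; AcOH quench
Reagents that add atoms: none
Why: Aldol addition of the γ-carbon of the β-keto ester dianion to the non-enolisable aldehydes (β-keto ester dianion aldol), with excess dianion and warming to reopen the lactolate that the first aldolate forms with the neighbouring formyl group; the new carbinol and α-methyl centres form as mixtures, which does not matter because steps 9 and 10 remove them.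

Step 9
Reactants: 17 bis-aldol
Product: 18 bis(3,5-diketo ester) (each of C1/C2 carries C(=O)CH2C(=O)CH(CH3)CO2Et)
Conditions: Dess–Martin periodinane (3 equiv), CH2Cl2, 25 °C
Reagents that add atoms: none
Why: Dess–Martin oxidation converts β-hydroxy ketones into 1,3-diketones under neutral conditions without retro-aldol cleavage, and a hemiketal formed between the first ketone and the remaining secondary alcohol is tertiary, so it reopens and is not over-oxidised.

Step 10
Reactants: 18 bis(3,5-diketo ester)
Product: 19 bis(4-hydroxy-3-methyl-2-oxo-2H-pyran-6-yl) di-tert-butyl ester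
Conditions: DBU (4 equiv), toluene, 25 → 60 °C; dilute HCl work-up
Reagents that add atoms: none
Why: DBU enolises each 3,5-diketo ester and the C5 enolate oxygen attacks the ethyl ester in a six-membered lactonisation with loss of ethanol (base-mediated 4-hydroxy-2-pyrone cyclisation), which also turns the mixed α-methyl centres into sp2 carbons.

Step 11
Reactants: 19 bis(hydroxypyrone)
Product: 20 bis(4-methoxy-3-methyl-2-oxo-2H-pyran-6-yl) di-tert-butyl ester
Conditions: Me2SO4 (4 equiv), K2CO3 (4 equiv), acetone, 25 → 56 °C
Reagents that add atoms: dimethyl sulfate, COS(=O)(=O)OC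
Why: O-Methylation of the vinylogous acid with dimethyl sulfate and K2CO3 in acetone (Williamson-type alkylation of the pyronate) is known to favour the 4-methoxy-2-pyrone over the 2-methoxy-4-pyrone isomer, and the tert-butyl esters are inert.

Step 12
Reactants: 20 bis(methoxypyrone) di-tert-butyl ester
Product: 21 target diacid
Conditions: CF3CO2H/CH2Cl2 (1:2), 0 → 25 °C
Reagents that add atoms: none
Why: Acidolysis of tert-butyl esters through the tert-butyl cation (loss of isobutene) frees both acids; 4-methoxy-2-pyrones tolerate CF3CO2H and the carboxyl-bearing carbons, flanked by quaternary centres, keep their cis configuration under acid.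

**Compound list**

1 | cis,trans,cis-cyclobutane-1,2,3,4-tetracarboxylic 1,2:3,4-dianhydride (both anhydride rings cis-fused, on opposite faces of the cyclobutane) | O1C(=O)[C@H]2[C@H](C(=O)O3)[C@H](C3=O)[C@H]2C1=O | starting material
2 | aniline | Nc1ccccc1 | starting material
3 | amic acid anhydride: C1 N-phenylcarboxamide and C2 CO2H (cis), C3/C4 cyclic anhydride on the opposite face; racemic | O=C(Nc1ccccc1)[C@H]2[C@H](C(=O)O3)[C@H](C3=O)[C@H]2C(=O)O | intermediate
4 | imide anhydride: N-phenylimide across C1/C2, cyclic anhydride across C3/C4, rings on opposite faces | N1(c3ccccc3)C(=O)[C@H]2[C@H](C(=O)O4)[C@H](C4=O)[C@H]2C1=O | intermediate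
5 | 2,4-dioxo-3-phenyl-3-azabicyclo[3.2.0]heptane-6,7-dicarboxylic acid; CO2H groups cis to each other and to the ring-fusion hydrogens, trans to the imide ring; meso | N1(c3ccccc3)C(=O)[C@H]2[C@H](C(=O)O)[C@H](C(=O)O)[C@H]2C1=O | intermediate
6 | monomethyl imide dicarboxylate, dilithium salt: 5 with one ring-fusion H replaced by CH3 cis to the carboxylates; racemic | N1(c3ccccc3)C(=O)[C@@]2(C)[C@H](C(=O)[O-])[C@H](C(=O)[O-])[C@H]2C1=O.[Li+].[Li+] | intermediate
7 | 1,5-dimethyl-2,4-dioxo-3-phenyl-3-azabicyclo[3.2.0]heptane-6,7-dicarboxylic acid; both CH3 cis to both CO2H, imide ring on the other face; meso | N1(c3ccccc3)C(=O)[C@@]2(C)[C@H](C(=O)O)[C@H](C(=O)O)[C@@]2(C)C1=O | intermediate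
8 | di-tert-butyl ester of 7 | N1(c3ccccc3)C(=O)[C@@]2(C)[C@H](C(=O)OC(C)(C)C)[C@H](C(=O)OC(C)(C)C)[C@@]2(C)C1=O | intermediate
9 | amic acid: C1 N-phenylcarboxamide and C2 CO2H (cis, opposite to the methyls and tert-butyl esters); racemic | O=C(Nc1ccccc1)[C@@]2(C)[C@H](C(=O)OC(C)(C)C)[C@H](C(=O)OC(C)(C)C)[C@@]2(C)C(=O)O | intermediate
10 | di-tert-butyl 1,5-dimethyl-2,4-dioxo-3-oxabicyclo[3.2.0]heptane-6,7-dicarboxylate; methyls and esters on one face, anhydride ring on the other; meso | O1C(=O)[C@@]2(C)[C@H](C(=O)OC(C)(C)C)[C@H](C(=O)OC(C)(C)C)[C@@]2(C)C1=O | intermediate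
11 | hydroxy acid: C1 CH2OH and C2 CO2H (cis), CH3 on C1/C2 and CO2tBu on C3/C4 on the other face; racemic | OC[C@@]1(C)[C@H](C(=O)OC(C)(C)C)[C@H](C(=O)OC(C)(C)C)[C@@]1(C)C(=O)O | intermediate
12 | di-tert-butyl 1,5-dimethyl-2-oxo-3-oxabicyclo[3.2.0]heptane-6,7-dicarboxylate (cis-fused lactone, esters trans to the lactone ring); racemic | O1C[C@@]2(C)[C@H](C(=O)OC(C)(C)C)[C@H](C(=O)OC(C)(C)C)[C@@]2(C)C1=O | intermediate
13 | diol: CH2OH and CH3 on each of C1/C2, CO2tBu on C3/C4; CH3 and esters all on one face, both CH2OH on the other; meso | OC[C@@]1(C)[C@H](C(=O)OC(C)(C)C)[C@H](C(=O)OC(C)(C)C)[C@@]1(C)CO | intermediate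
14 | dialdehyde: CHO and CH3 on each of C1/C2, same relative configuration as 13; meso | O=C[C@@]1(C)[C@H](C(=O)OC(C)(C)C)[C@H](C(=O)OC(C)(C)C)[C@@]1(C)C=O | intermediate
15 | ethyl 2-methyl-3-oxobutanoate | CCOC(=O)C(C)C(C)=O | starting material
16 | dilithium dienolate (2,4-dianion) of 15 | C=C([O-])C(C)=C([O-])OCC.[Li+].[Li+] | intermediate
17 | bis-aldol: each of C1/C2 carries CH3 and CH(OH)CH2C(=O)CH(CH3)CO2Et; ring configuration as 13, side-chain centres as mixtures | CCOC(=O)C(C)C(=O)CC(O)[C@@]1(C)[C@H](C(=O)OC(C)(C)C)[C@H](C(=O)OC(C)(C)C)[C@@]1(C)C(O)CC(=O)C(C)C(=O)OCC | intermediate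
18 | bis(3,5-diketo ester): each of C1/C2 carries CH3 and C(=O)CH2C(=O)CH(CH3)CO2Et (largely enolised) | CCOC(=O)C(C)C(=O)CC(=O)[C@@]1(C)[C@H](C(=O)OC(C)(C)C)[C@H](C(=O)OC(C)(C)C)[C@@]1(C)C(=O)CC(=O)C(C)C(=O)OCC | intermediate
19 | di-tert-butyl ester with a 4-hydroxy-3-methyl-2-oxo-2H-pyran-6-yl group and CH3 on each of C1/C2; pyrones on one face, CH3 and esters on the other; meso | Oc1cc([C@@]2(C)[C@H](C(=O)OC(C)(C)C)[C@H](C(=O)OC(C)(C)C)[C@@]2(C)c2cc(O)c(C)c(=O)o2)oc(=O)c1C | intermediate
20 | di-tert-butyl ester with a 4-methoxy-3-methyl-2-oxo-2H-pyran-6-yl group and CH3 on each of C1/C2; configuration as 19; meso | COc1cc([C@@]2(C)[C@H](C(=O)OC(C)(C)C)[C@H](C(=O)OC(C)(C)C)[C@@]2(C)c2cc(OC)c(C)c(=O)o2)oc(=O)c1C | intermediate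
21 | CNP0574758.1: cyclobutane diacid, 4-methoxy-3-methyl-2-oxo-2H-pyran-6-yl and CH3 on each of C1/C2, CO2H on C3/C4; both CH3 and both CO2H on one face, both pyrones on the other; meso | COc1cc([C@@]2(C)[C@H](C(=O)O)[C@H](C(=O)O)[C@@]2(C)c2cc(OC)c(C)c(=O)o2)oc(=O)c1C | target

**Step count and risks**

Total steps: 12. Longest linear sequence: 12 steps (1 → 21); 15 enters at step 8.

The three steps most likely to fail:

(a) The double methylation, step 2. The tri- and tetra-lithiated species may dissolve poorly and enolise incompletely. The second methylation has to build a quaternary centre next to the first and may stall at the monomethyl stage. A slow alkylation also leaves room for O-methylation of the carboxylates or for fragmentation of the strained ring. The fallback forms the cyclobutane with the methyls already in place instead of alkylating it. It sets out from aniline 2, which is condensed with commercial 2,3-dimethylmaleic anhydride (AcOH, reflux) to 2,3-dimethyl-N-phenylmaleimide F1. Sensitised [2+2] photocycloaddition of F1 with an excess of maleic anhydride (acetone as solvent and sensitiser, hν > 300 nm) should give the cis,anti,cis 1,2-dimethyl imide anhydride F2. Both rings are necessarily cis-fused and the anti arrangement is favoured sterically; the insoluble maleic anhydride homodimer is filtered off. Hydrolysis of the anhydride ring of F2 in warm aqueous THF comes back to the route at 7.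

(b) The double aldol addition, step 8. After the first addition the aldolate can add to the neighbouring formyl group, and if this lactolate does not reopen the second addition stalls; warming to force it may instead cause retro-aldol cleavage. The fallback replaces the aldol chain extension by a methyl ketone route and sets out from dialdehyde 14. Excess MeMgBr (THF, −78 → 0 °C; magnesium lactolates reopen readily) should give the bis(1-hydroxyethyl) compound F3. Dess–Martin periodinane oxidises it to the bis-acetyl compound F4. LiN(SiMe3)2 with Me3SiCl as internal quench (THF, −78 °C) gives the bis(trimethylsilyl enol ether) F5. Acylative pyrone annulation of F5 with 2-methylmalonyl dichloride (Et2O, −78 → 0 °C; C-acylation of the enol ether, then lactonisation) gives both 4-hydroxy-3-methyl-2-pyrone rings and comes back to the route at 19, skipping 17 and 18.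

(c) The imide-to-anhydride exchange, step 4. Hydroxide attack at the hindered carbonyls may be slow. On acidification the amic acid may close back to the imide instead of expelling aniline, and long acid exposure may start to cleave the tert-butyl esters. The fallback opens the imide reductively instead of hydrolytically and sets out from 8. NaBH4 in iPrOH/H2O at 25 °C should reduce one imide carbonyl and open the ring to the hydroxy anilide F6, which cannot re-form an imide. Warming with AcOH (80 °C) lactonises F6 with loss of aniline (borohydride cleavage of N-substituted imides) and comes back to the route at lactone 12, skipping 10 and 11.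

**Further compounds**

F1 | step 2 | 2,3-dimethyl-N-phenylmaleimide | CC1=C(C)C(=O)N(c2ccccc2)C1=O
F2 | step 2 | cis,anti,cis 1,2-dimethyl imide anhydride (N-phenylimide across the methyl-bearing C1/C2, anhydride across C3/C4 on the opposite face) | N1(c3ccccc3)C(=O)[C@@]2(C)[C@H](C(=O)O4)[C@H](C4=O)[C@@]2(C)C1=O
F3 | step 8 | bis(1-hydroxyethyl) compound (CH(OH)CH3 and CH3 on each of C1/C2, CO2tBu on C3/C4; carbinol centres as a mixture) | CC(O)[C@@]1(C)[C@H](C(=O)OC(C)(C)C)[C@H](C(=O)OC(C)(C)C)[C@@]1(C)C(C)O
F4 | step 8 | bis-acetyl compound (C(=O)CH3 and CH3 on each of C1/C2; meso) | CC(=O)[C@@]1(C)[C@H](C(=O)OC(C)(C)C)[C@H](C(=O)OC(C)(C)C)[C@@]1(C)C(C)=O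
F5 | step 8 | bis(trimethylsilyl enol ether) of F4 | C=C(O[Si](C)(C)C)[C@@]1(C)[C@H](C(=O)OC(C)(C)C)[C@H](C(=O)OC(C)(C)C)[C@@]1(C)C(=C)O[Si](C)(C)C
F6 | step 4 | hydroxy anilide (C1 CH2OH, C2 C(=O)NHPh, cis; CH3 and CO2tBu on the other face; racemic) | OC[C@@]1(C)[C@H](C(=O)OC(C)(C)C)[C@H](C(=O)OC(C)(C)C)[C@@]1(C)C(=O)Nc1ccccc1
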